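The data are simulated for substances that don't exist; scatter was added.

26.4% of the Q charged is the number to watch: maple's late readings of E average that share, and I call it the ceiling share, the E at the stop divided by the Q charged. Cedar's last reading stands at 25.8% and oak's at 25.5%, though L differs from maple's 3.00 M. So I read the stop as Q leaving by two ways, one of them unseen, with Q the limiting reagent in cedar, oak, birch and maple.

| flask | Q | L | time |
|---|---|---|---|
| cedar | 0.500 M | 1.00 M |  |
| oak | 0.200 M | 0.700 M |  |
| birch | 0.750 M | 1.00 M |  |
| maple | 0.500 M | 3.00 M |  |
| elm | 1.00 M | 1.00 M | 21 min |

- cedar run (time / min: [E] / M): 4.2: 0.0663; 8.4: 0.0974; 13: 0.1160; 17: 0.1247; 21: 0.1292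
- oak run (time / min: [E] / M): 4.2: 0.0287; 8.4: 0.0420; 13: 0.0472; 17: 0.0502; 21: 0.0510
- birch run (time / min: [E] / M): 4.2: 0.0798; 8.4: 0.1282; 13: 0.1564; 17: 0.1742; 21: 0.1794
- maple run (time / min: [E] / M): 4.2: 0.0962; 8.4: 0.1240; 13: 0.1309; 17: 0.1348; 21: 0.1310

(standard deviation of a reading: 0.002 M)

- how the opening rate goes with [Q] round the charge of the cedar run: the exponent of the rate at two percent of Q gone to E (one fixed amount of E, the same in the runs compared)
- how the opening rate goes with [L] round the charge of the cedar run: the exponent of the rate at two percent of Q gone to E
- E in the elm run at 21 min, as a share of the Q charged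

- Overall: Q + L -> E.
- Constant volume, constant temperature.
- A reading of a species includes what of it is bound.
- "The second partner" is L.
- An order is taken over about fifteen percent of the charge, up and down.

Control passes from the opening slope to the ceiling at a crossing time, where the straight slope would meet the ceiling. Taking an exponential rise through the first reading, I get 6.04 min for cedar and 8.16 min for birch. Extended in equal steps of [Q], that gives 10.3 min for elm.

Elm charges Q and L equally, so I bracket it with two versions. In the first I hold [L] at its charge, so the rise is exponential, pseudo-first-order, giving 23.0% at 21 min. In the second, Q and L fall together and the rise is hyperbolic, giving 17.8%, which is lower.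

I place the real curve by the last birch reading. Its versions give 0.183 M and 0.143 M, and its reading of 0.1794 M lies 9.47% of the way down. The same place in elm gives me 22.5%, an estimate, since birch charges more L than Q and elm charges equal amounts.

The forecast gives 0.58, 0.68 and 23%, and says of the stop that “a limited reactive share of Q, or a loss of activity tied to turnover, would fit”.

The flask gives an exponent of 0.68 in [Q], 0.58 in [L], and 22.3% for elm, which is 84.5% of the ceiling share.

    Q + L → E (0.5022 /M/min)
    Q + L → G (1.398 /M/min)
    2 Q ⇌ Q2, settled at all times (4.040 /M)
    2 L ⇌ L2, settled at all times (11.10 /M)

Q and L go to G with a constant of 1.40 /M/min, 2.78 times that of the step to E, and this ratio is the selectivity factor of the pair. With the ceiling share, birch's crossing time puts its E at a quarter of the Q charged at 23.7 min, and the birch run gets there at 23.0 min.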